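**Retrosynthetic overview**

1. Target 9 ⇒ (13S)-labdane-8α,15-diol 8 (selective acetylation of the primary 15-OH) ⇒ tert-butyl ester 7 (hydride reduction).
2. Key disconnection C12–C13: 7 ⇒ tert-butyl crotonate 4 plus a C12 carbanion equivalent made by polarity reversal of an aldehyde (NH2-hydrazone 5, which loses N2 after the C–C bond forms). Both carbons are natively electrophilic; a chiral Ru catalyst sets C13.
3. Hydrazone 5 ⇒ sclareolide lactol 2 ⇒ (+)-sclareolide 1 (partial reduction).
4. Rings: none is formed. The trans-decalin with C5, C8, C9 and C10 is taken intact from 1; its lactone ring is opened in steps 1–2.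

Assumption: the facial preference of the chiral Ru catalyst in step 2 cannot be predicted with certainty; the enantiomer of Me-BPE that gives 13S is identified in a pilot run, and the route is written for it.

**Route**

Step 1
Reactants: 1 (+)-sclareolide
Product: 2 sclareolide lactol (3aR,5aS,9aS,9bR)-3a,6,6,9a-tetramethyldodecahydronaphtho[2,1-b]furan-2-ol (both C2 anomers)
Conditions: DIBAL-H (1.2 equiv), CH2Cl2, −78 °C; Rochelle salt work-up
Reagents that add atoms: none
Why: Partial reduction of a lactone to a lactol with DIBAL-H: the tetrahedral aluminium hemiacetal survives at −78 °C and collapses only on work-up, so the aldehyde oxidation level is kept; the new anomeric centre (C12) forms as a mixture that is erased in step 2, and the four decalin stereocentres are untouched.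

Step 2
Reactants: 2 sclareolide lactol; 3 hydrazine monohydrate; 4 tert-butyl (E)-but-2-enoate
Product: 7 tert-butyl (3S)-5-[(1R,2R,4aS,8aS)-2-hydroxy-2,5,5,8a-tetramethyldecahydronaphthalen-1-yl]-3-methylpentanoate, via hydrazone 5 (not isolated), via alkyl diazene 6 (not isolated)
Conditions: N2H4·H2O (1.2 equiv), THF, rt, 1 h; then 4 (2 equiv), [Ru(p-cymene)Cl2]2 (2.5 mol%), Me-BPE (5.5 mol%, whichever enantiomer leads to 13S in 7), K3PO4 (0.5 equiv), THF, 50 °C, 24 h
Reagents that add atoms: none
Why: Proposed new method: the lactol opens to its hydroxy aldehyde and condenses to NH2-hydrazone 5, which binds Ru(II) through nitrogen, is deprotonated by phosphate and attacks the β-carbon of the Ru-bound crotonate through its carbon (C12, umpoled from the aldehyde) in a six-membered chair-like transition state to give alkyl diazene 6, which loses N2 under the basic conditions (Wolff–Kishner-type) and leaves C12 as CH2; the C2-symmetric, electron-rich bisphosphine on Ru in that transition state differentiates the two faces of the (E)-enoate and sets C13 (S) under catalyst control (the decalin centres are too remote to interfere), and the tert-butyl ester resists hydrazinolysis; the closest known reaction is the Ru/dmpe-catalysed conjugate addition of aldehyde hydrazones as alkyl carbanion equivalents to α,β-unsaturated esters, known only with achiral ligands.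

Step 3
Reactants: 7 tert-butyl (3S)-5-[(1R,2R,4aS,8aS)-2-hydroxy-2,5,5,8a-tetramethyldecahydronaphthalen-1-yl]-3-methylpentanoate
Product: 8 (13S)-labdane-8α,15-diol (1R,2R,4aS,8aS)-1-[(3S)-5-hydroxy-3-methylpentyl]-2,5,5,8a-tetramethyldecahydronaphthalen-2-ol
Conditions: LiAlH4 (2 equiv), THF, 0 °C → 40 °C; Fieser work-up
Reagents that add atoms: none
Why: Hydride reduction of an ester to a primary alcohol; the tertiary alcohol is only deprotonated, and C13, being β to the carbonyl, cannot epimerise.

Step 4
Reactants: 8 (13S)-labdane-8α,15-diol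
Product: 9 (3S)-5-[(1R,2R,4aS,8aS)-2-hydroxy-2,5,5,8a-tetramethyldecahydronaphthalen-1-yl]-3-methylpentyl acetate (target)
Conditions: Ac2O (1.2 equiv), pyridine, CH2Cl2, 0 °C → rt
Reagents that add atoms: acetic anhydride, CC(=O)OC(C)=O
Why: Chemoselective O-acetylation (acyl transfer): the unhindered primary 15-OH reacts at room temperature, whereas the tertiary 8-OH, flanked by the axial C8 methyl and the C9 side chain, is inert to Ac2O/pyridine without DMAP or heat, so the monoacetate forms without touching any stereocentre.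

**Compound list**

1 | (+)-sclareolide, (3aR,5aS,9aS,9bR)-3a,6,6,9a-tetramethyldecahydronaphtho[2,1-b]furan-2(1H)-one | O=C1C[C@@H]2[C@@]3(C)CCCC(C)(C)[C@@H]3CC[C@@]2(C)O1 | starting material
2 | sclareolide lactol, (3aR,5aS,9aS,9bR)-3a,6,6,9a-tetramethyldodecahydronaphtho[2,1-b]furan-2-ol (both C2 anomers; ring-chain tautomer of the 8α-hydroxy-12-aldehyde) | OC1C[C@@H]2[C@@]3(C)CCCC(C)(C)[C@@H]3CC[C@@]2(C)O1 | intermediate
3 | hydrazine monohydrate | NN.O | starting material
4 | tert-butyl (E)-but-2-enoate (tert-butyl crotonate) | C/C=C/C(=O)OC(C)(C)C | starting material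
5 | (E)-hydrazone of 2-[(1R,2R,4aS,8aS)-2-hydroxy-2,5,5,8a-tetramethyldecahydronaphthalen-1-yl]acetaldehyde (not isolated) | N/N=C/C[C@@H]1[C@@]2(C)CCCC(C)(C)[C@@H]2CC[C@@]1(C)O | intermediate
6 | tert-butyl (3R)-4-diazenyl-5-[(1R,2R,4aS,8aS)-2-hydroxy-2,5,5,8a-tetramethyldecahydronaphthalen-1-yl]-3-methylpentanoate (both C4 epimers; methyl carbon arranged in space as in 7, descriptor changed only by CIP priority; not isolated) | CC(C)(C)OC(=O)C[C@@H](C)C(N=N)C[C@@H]1[C@@]2(C)CCCC(C)(C)[C@@H]2CC[C@@]1(C)O | intermediate
7 | tert-butyl (3S)-5-[(1R,2R,4aS,8aS)-2-hydroxy-2,5,5,8a-tetramethyldecahydronaphthalen-1-yl]-3-methylpentanoate (tert-butyl (13S)-8α-hydroxylabdan-15-oate) | CC(C)(C)OC(=O)C[C@@H](C)CC[C@@H]1[C@@]2(C)CCCC(C)(C)[C@@H]2CC[C@@]1(C)O | intermediate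
8 | (13S)-labdane-8α,15-diol, (1R,2R,4aS,8aS)-1-[(3S)-5-hydroxy-3-methylpentyl]-2,5,5,8a-tetramethyldecahydronaphthalen-2-ol | OCC[C@@H](C)CC[C@@H]1[C@@]2(C)CCCC(C)(C)[C@@H]2CC[C@@]1(C)O | intermediate
9 | (13S)-8α-hydroxylabdan-15-yl acetate, (3S)-5-[(1R,2R,4aS,8aS)-2-hydroxy-2,5,5,8a-tetramethyldecahydronaphthalen-1-yl]-3-methylpentyl acetate | CC(=O)OCC[C@@H](C)CC[C@@H]1[C@@]2(C)CCCC(C)(C)[C@@H]2CC[C@@]1(C)O | target

**Totals**

Total step count: 4. Longest linear sequence: 4 steps (1 → 2 → 7 → 8 → 9).

**Steps most likely to fail, with fallbacks**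

Step 2 (highest risk). A β-methyl enoate is at the slow end of the acceptor range for this Ru chemistry. Aliphatic NH2-hydrazones can also divert to the azine or to plain Wolff–Kishner reduction. The 13S:13R ratio under ligand control is untested, and the two C13 epimers will be hard to separate; a modest ratio could at best be upgraded by recrystallising diol 8.

Fallback, setting out from 2 and coming back at 8: the C12–C13 bond is made by a reagent-controlled homoaldol reaction of a homoenolate equivalent. (E)-But-2-en-1-yl N,N-diisopropylcarbamate F1 is prepared from (E)-crotyl alcohol and diisopropylcarbamoyl chloride. It is lithiated with n-BuLi/(+)-sparteine (pentane–cyclohexane, −78 °C, crystallisation-induced resolution), transmetalated with Ti(OiPr)4 and added in excess (2.5 equiv) to lactol 2, which reacts as its open hydroxy aldehyde. The product is the (Z)-anti homoaldol adduct (1Z,3R,4S)-4-hydroxy-5-[(1R,2R,4aS,8aS)-2-hydroxy-2,5,5,8a-tetramethyldecahydronaphthalen-1-yl]-3-methylpent-1-en-1-yl N,N-diisopropylcarbamate F2, with the methyl-bearing carbon fixed by the diamine; (−)-sparteine is used instead if the first run gives the 13R series. The now superfluous C12 hydroxyl is converted with thiocarbonyldiimidazole/DMAP (the tertiary 8-OH does not react) into the O-(imidazol-1-ylthiocarbonyl) derivative of the homoaldol adduct F3. Bu3SnH/AIBN in toluene at 90 °C (Barton–McCombie deoxygenation) then gives (1Z,3S)-5-[(1R,2R,4aS,8aS)-2-hydroxy-2,5,5,8a-tetramethyldecahydronaphthalen-1-yl]-3-methylpent-1-en-1-yl N,N-diisopropylcarbamate F4. Hydrogenation (H2, Pd/C, EtOAc) gives the saturated (3S)-5-[(1R,2R,4aS,8aS)-2-hydroxy-2,5,5,8a-tetramethyldecahydronaphthalen-1-yl]-3-methylpentyl N,N-diisopropylcarbamate F5. LiAlH4 in refluxing THF cleaves the carbamate to diol 8, and step 4 follows.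

Step 1. The risk is over-reduction to the diol, or a lactol/lactone mixture, if temperature or stoichiometry drifts.

Fallback, setting out from 1 and coming back at 2: sclareolide is reduced completely with LiAlH4 (THF, 0 °C → rt) to ambradiol, (1R,2R,4aS,8aS)-1-(2-hydroxyethyl)-2,5,5,8a-tetramethyldecahydronaphthalen-2-ol F6. Only its primary alcohol is then oxidised with SO3·pyridine/DMSO/Et3N (1.2 equiv, CH2Cl2, 0 °C); the tertiary alcohol cannot be oxidised, and the hydroxy aldehyde closes to lactol 2. Any over-oxidised material is sclareolide 1 and is recycled.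

Step 4. The risk is small: some dehydration of the tertiary 8-OH by adventitious acid, or traces of diacetate if forcing conditions are needed to reach full conversion.

Fallback, setting out from 8 and coming back at 9: enzymatic transesterification instead of chemical acylation, using immobilised Candida antarctica lipase B with vinyl acetate in MTBE at 30 °C. The enzyme acylates only the primary hydroxyl under neutral conditions, and no new compound lies on the way.

**Further compounds**

F1 | step 2 | (E)-but-2-en-1-yl N,N-diisopropylcarbamate | C/C=C/COC(=O)N(C(C)C)C(C)C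
F2 | step 2 | (1Z,3R,4S)-4-hydroxy-5-[(1R,2R,4aS,8aS)-2-hydroxy-2,5,5,8a-tetramethyldecahydronaphthalen-1-yl]-3-methylpent-1-en-1-yl N,N-diisopropylcarbamate | CC(C)N(C(C)C)C(=O)O/C=C\[C@@H](C)[C@@H](O)C[C@@H]1[C@@]2(C)CCCC(C)(C)[C@@H]2CC[C@@]1(C)O
F3 | step 2 | O-(imidazol-1-ylthiocarbonyl) derivative of F2 at the secondary hydroxyl | CC(C)N(C(C)C)C(=O)O/C=C\[C@@H](C)[C@@H](OC(=S)n1ccnc1)C[C@@H]1[C@@]2(C)CCCC(C)(C)[C@@H]2CC[C@@]1(C)O
F4 | step 2 | (1Z,3S)-5-[(1R,2R,4aS,8aS)-2-hydroxy-2,5,5,8a-tetramethyldecahydronaphthalen-1-yl]-3-methylpent-1-en-1-yl N,N-diisopropylcarbamate | CC(C)N(C(C)C)C(=O)O/C=C\[C@@H](C)CC[C@@H]1[C@@]2(C)CCCC(C)(C)[C@@H]2CC[C@@]1(C)O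
F5 | step 2 | (3S)-5-[(1R,2R,4aS,8aS)-2-hydroxy-2,5,5,8a-tetramethyldecahydronaphthalen-1-yl]-3-methylpentyl N,N-diisopropylcarbamate | CC(C)N(C(C)C)C(=O)OCC[C@@H](C)CC[C@@H]1[C@@]2(C)CCCC(C)(C)[C@@H]2CC[C@@]1(C)O
F6 | step 1 | ambradiol, (1R,2R,4aS,8aS)-1-(2-hydroxyethyl)-2,5,5,8a-tetramethyldecahydronaphthalen-2-ol | OCC[C@@H]1[C@@]2(C)CCCC(C)(C)[C@@H]2CC[C@@]1(C)O
F0 | step 4 | none | none
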